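The data are calculated with constants of no real substance.

The vessel holds starting complex and incoming ligand, closed and stirred at one temperature, and the two earlier runs show how the starting complex disappears.

| flask | starting complex | incoming ligand | remark | time |
|---|---|---|---|---|
| south-east | 16 mM | 8.2 mM | run made earlier |  |
| west | 16 mM | 17 mM | run made earlier |  |
| beta | 16 mM | 16.0 mM |  | 3.0 d |
| gamma | 16 mM | 21.0 mM |  | 3.0 d |

| run | time / h | starting complex / % | complex with two exchanged / % |
|---|---|---|---|
| south-east | 3.00 | 85.3 | 0 |
| south-east | 5.00 | 76.7 | 0.1 |
| south-east | 8.00 | 67.2 | 0.9 |
| south-east | 12.0 | 57.0 | 1.7 |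
| south-east | 20.0 | 43.0 | 2.6 |
| south-east | 40.0 | 25.8 | 5.2 |
| west | 3.00 | 76.2 | 1.5 |
| west | 5.00 | 64.4 | 1.6 |
| west | 8.00 | 51.6 | 2.5 |
| west | 12.0 | 39.2 | 4.3 |
| west | 20.0 | 24.8 | 7.0 |
| west | 40.0 | 13.1 | 8.7 |

(readings scatter by 0.5 percentage points)

- the numbers in the tables scatter with a standard deviation of 0.5 percentage points
- what has gone from starting complex into another species counts as reacted, even if it can come back

* part of the starting complex that has reacted at the end, beta
* part of the starting complex that has reacted at the end, gamma
* what raising the concentration of incoming ligand from its lowest to its highest value here does to the part of the starting complex that has reacted (changes below 5 percentage points count as none) (it rises / it falls / no change)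

Let f be the fraction of starting complex left, c the charge of incoming ligand and t the time. Late in both runs, 1/f against t, a second-order plot, runs nearly straight, and at the last reading it stands higher in west, the run with more ligand. With the starting complex charged at 16 mM in every flask, that suggests freezing one number, the ligand-time constant σ = (1/f − 1)/(ct). As readings at the last point, σ is 8.77 /M/h in south-east and 9.76 /M/h in west. West's charge, 17 mM, stands between those of beta and gamma, so the west value is the one frozen.

South-east had reacted 74.2% at 40.0 h. Turning the ligand up to beta's 16.0 mM with that time held gives 86.2% by this reckoning. Turning the time up to 3.0 d with south-east's ligand held gives 85.2% by the same reckoning. Both turned together give 91.8% for beta, and gamma's charge gives 93.7%. The gap of 1.8 percentage points is smaller than the 5 points that counts as a change, so this reckoning says no change.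

The forecast differs on the trend, giving 92%, 95% and "it rises": “From 8.2 to 21 mM, reacted rises from about 87% to about 95%.”

The flask gives 91.3% for beta and 93.6% for gamma, a difference of 2.3 points, hence no change.

    starting complex + incoming ligand → leaving ligand + complex with one exchanged (k = 2.10 /M/h)
    complex with one exchanged + incoming ligand → leaving ligand + complex with two exchanged (k = 3.30 /M/h)
    complex with two exchanged + incoming ligand → leaving ligand + complex with three exchanged (k = 5.00 /M/h)
    leaving ligand + starting complex ⇌ idle adduct, settled at all times (K = 600 /M)
    2 starting complex → self-condensation product (k = 0.780 /M/h)

At the end of beta, idle adduct stands at 35.9%, more than the 8.71% of starting complex. Read back from beta's end, σ is 9.09 /M/h. Carried to the gamma flask read at 20 h, the frozen σ gives 80.4% reacted, and that flask stands at 80.6%.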